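**Plan** (positions in briarane numbering: ring A = C1, C10–C14; ring B = C1–C10; lactone = C7, C8, C17, C19, O; TBS = tert-butyldimethylsilyl)
- Cuts: ring B at C3=C4 (ring-closing metathesis) and C4–C5 (Stille); lactone O–C7 (iodolactonisation); C8–C17 and C7–C8 (additions to a C8 acyl group); C9–C10 ([3,3] shift); ring A at C12–C13 and C14–C1 ([4+2]).
- Enabling feature: quaternary C1 of ring A lies between two cis oxygenated carbons, C2 and C14. A vinylboron unit (future C13–C14) hung on the C2 oxygen reaches a C12=C11–C10=C1 diene, and its C–B bond becomes the C14–O bond.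
- Forward order: acyclic Z-dienol → ring A by tethered cycloaddition → C9/C10 and the C11 exocyclic methylene by Ireland–Claisen → C8 carbinol and lactone ring → dienyl arm → ring B last.
- Stereochemistry: C2 from a Sharpless kinetic resolution; C1 and C14 relayed from C2 through the tether; C10/C9 from the chair Claisen on the open face of ring A; C8 by Felkin–Anh addition; C7 by hydroxyl-directed iodolactonisation; C17 by equilibration; 5E from Wittig/iodination; 3Z from ring strain.

Key step: step 5

Step 1
Reactants: 1 (±)-pent-1-en-4-yn-3-ol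
Product: 2 (S)-pent-1-en-4-yn-3-ol
Conditions: Ti(OiPr)4 (0.15 equiv), L-(+)-diisopropyl tartrate (0.2 equiv), t-BuOOH (0.6 equiv), 4 Å MS, CH2Cl2, −20 °C; recover unreacted alcohol
Reagents that add atoms: none
Why: Sharpless kinetic resolution of a secondary allylic alcohol, in which the (R)-enantiomer should be epoxidised much faster with the L-(+)-tartrate, so the unreacted (S)-alcohol is recovered and fixes C2 of the target.

Step 2
Reactants: 2 (S)-pent-1-en-4-yn-3-ol
Product: 4 (3S,1Z)-1-iodo-2-methylpenta-1,4-dien-3-ol, via alkenylmagnesium alkoxide chelate 3 (not isolated)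
Conditions: MeMgBr (3.5 equiv), CuI (0.1 equiv), THF, −20 °C → rt; then I2, −78 → 0 °C; aq. NH4Cl
Reagents that add atoms: methylmagnesium bromide, C[Mg]Br; iodine, II
Why: Copper-catalysed anti-carbomagnesiation of the propargylic alkoxide puts methyl on the internal alkyne carbon and magnesium on the terminal carbon inside a five-membered chelate, so iodinolysis should give the Z-iodide (iodine cis to the carbinol) without touching C2.

Step 3
Reactants: 4 (3S,1Z)-1-iodo-2-methylpenta-1,4-dien-3-ol; 5 2-bromoprop-2-en-1-ol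
Product: 7 (3Z,5S)-4-methyl-2-methylidenehepta-3,6-diene-1,5-diol, via alkenylzinc reagent 6 (not isolated)
Conditions: 5, t-BuLi (3 equiv), Et2O, −78 °C; ZnCl2, −78 → 0 °C; then 4, Pd(PPh3)4 (5 mol%), THF, rt (zinc reagent in excess)
Reagents that add atoms: none
Why: Negishi coupling of the alkenyl iodide with the 2-propenylzinc reagent should proceed with retention of the Z geometry and tolerate the metal alkoxides, giving the 2-substituted Z-diene.

Step 4
Reactants: 7 diene diol; 8 2-[(tert-butyldimethylsilyl)oxy]acetic acid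
Product: 9 (3Z,5S)-5-hydroxy-4-methyl-2-methylidenehepta-3,6-dien-1-yl 2-[(tert-butyldimethylsilyl)oxy]acetate
Conditions: 8 (1.05 equiv), DCC, DMAP (cat.), CH2Cl2, −20 → 0 °C
Reagents that add atoms: none
Why: Steglich esterification should acylate the unhindered primary allylic hydroxyl much faster than the secondary carbinol flanked by the trisubstituted alkene.

Step 5
Reactants: 9 dienol glycolate; 10 dibutyl vinylboronate
Product: 13 ring A diol glycolate, via tethered vinylboronate 11 (not isolated), via oxaborolane cycloadduct 12 (not isolated)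
Conditions: 10 (2 equiv), BHT (cat.), toluene, 130 °C, sealed tube; then anhydrous Me3NO (3 equiv), THF, 65 °C; aq. NaHCO3 work-up
Reagents that add atoms: trimethylamine N-oxide, C[N+](C)(C)[O-]
Why: Ester exchange at the C2 hydroxyl ties the vinylboron unit to the diene, and a thermal concerted [4+2] cycloaddition then joins C12 to C13 and C14 to C1; the closest known reaction type is the alkenylboronate-tethered intramolecular Diels–Alder reaction of dienols with oxidative cleavage of the tether. Ring A closes as a cyclohexene by [4+2] cycloaddition, and the transient 1,2-oxaborolane closes in the fused mode of a three-atom tether (C2–O–B), which on a Z-diene terminus can only give the cis ring fusion. The new quaternary C1 is controlled by the C2 carbinol: allylic 1,3-strain holds the C2–H bond in the diene plane towards C12, the vinyl group points away, and the oxygen-bound dienophile is delivered to the face syn to that oxygen. C14 is controlled by the cis fusion (boron exo, cis to C2), and oxidation of the C–B bond with retention should leave the C14 hydroxyl cis to C2 and trans to the C15 methyl. The step needs regioselectivity (C14 to C1, not to C12), which the short tether secures and the para-directing 2-acyloxymethyl group of the diene reinforces. It also needs the cycloaddition to outrun a 1,5-hydrogen shift of the Z-diene, which intramolecularity and the lowest workable temperature should secure.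

Step 6
Reactants: 13 ring A diol glycolate
Product: 14 2,14-bis-O-TBS ether of 13
Conditions: TBSOTf (2.5 equiv), 2,6-lutidine, CH2Cl2, −78 → 0 °C
Reagents that add atoms: tert-butyldimethylsilyl trifluoromethanesulfonate, CC(C)(C)[Si](C)(C)OS(=O)(=O)C(F)(F)F
Why: Silylation with the silyl triflate should protect both hindered secondary hydroxyls without enolising the ester, and the bulky C14 silyl ether later helps to screen the α face of ring A.

Step 7
Reactants: 14 bis-silyl ether
Product: 17 (9S,10S)-silyloxy acid with C11 exocyclic methylene, via silyl ketene acetal 15 (not isolated), via trimethylsilyl ester 16 (not isolated)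
Conditions: LDA (1.3 equiv), THF–HMPA (4:1), −78 °C; Me3SiCl; → rt, then 50 °C; dilute aq. citric acid work-up
Reagents that add atoms: none
Why: Ireland–Claisen rearrangement, in which enolisation in THF–HMPA gives the ketene acetal with the two silyloxy groups cis and the chair transition state with the E-configured ring terminus gives the syn C9/C10 pair together with the C11 exocyclic methylene; the new bond should form on the β face of C10 because the α face is screened in either half-chair, by the pseudoaxial C2 branch or by the axial C14 silyloxy group.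

Step 8
Reactants: 17 silyloxy acid
Product: 19 N-methoxy-N-methylamide, via acyl imidazole 18 (not isolated)
Conditions: CDI (1.2 equiv), CH2Cl2, rt; then MeNHOMe·HCl, rt
Reagents that add atoms: N,O-dimethylhydroxylamine hydrochloride, CNOC.Cl
Why: Amide formation through the acyl imidazole is mild enough for the hindered α-silyloxy acid and should not epimerise C9.

Step 9
Reactants: 19 N-methoxy-N-methylamide
Product: 20 vinyl ketone (C8 ketone carrying C7=C6)
Conditions: CH2=CHMgBr (2.5 equiv), THF, −20 → 0 °C; poured into cold aq. NH4Cl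
Reagents that add atoms: vinylmagnesium bromide, C=C[Mg]Br
Why: Grignard addition to the N-methoxy-N-methylamide stops at the ketone stage, and the cold acidic quench avoids conjugate addition of the released amine.

Step 10
Reactants: 20 vinyl ketone; 21 propanoic acid
Product: 23 β-hydroxy acid (C8 tertiary carbinol; C17 epimers), via dilithium propene-1,1-diolate 22 (not isolated)
Conditions: 21, LDA (2.1 equiv), THF, 0 °C → rt; then 20, −78 °C; aq. NH4Cl quench at −78 °C
Reagents that add atoms: none
Why: Aldol-type 1,2-addition of the carboxylic acid dianion to the ketone, in which the bulky non-chelating C9 silyl ether should impose polar Felkin–Anh selectivity (attack anti to the C9–O bond) and so give the required C8 configuration, while C17 forms as a mixture that step 16 corrects.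

Step 11
Reactants: 23 β-hydroxy acid
Product: 24 iodomethyl γ-lactone (C7 set; C17 epimers)
Conditions: I2 (3 equiv), NaHCO3, MeCN/H2O, 0 °C, dark
Reagents that add atoms: iodine, II
Why: Kinetic 5-exo iodolactonisation, in which the allylic C8 hydroxyl should direct the iodomethyl group cis to itself and trans to the bulky C9 branch (setting C7), and only the alkene that the carboxylate can capture in a five-membered ring is consumed because iodonium formation is reversible.

Step 12
Reactants: 24 iodomethyl lactone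
Product: 26 C6 aldehyde, via alkoxysulfonium tetrafluoroborate 25 (not isolated)
Conditions: AgBF4 (1.5 equiv), DMSO, rt; then Et3N
Reagents that add atoms: dimethyl sulfoxide, CS(C)=O
Why: Kornblum oxidation, in which silver-assisted displacement of the primary iodide by the sulfoxide and base-induced collapse of the alkoxysulfonium salt give the aldehyde under conditions that should not epimerise C7.

Step 13
Reactants: 26 C6 aldehyde
Product: 27 (E)-enal (C5=C6, C16 aldehyde)
Conditions: Ph3P=CHCHO (1.5 equiv), toluene, 50 °C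
Reagents that add atoms: (triphenylphosphoranylidene)acetaldehyde, O=CC=P(c1ccccc1)(c1ccccc1)c1ccccc1
Why: Wittig reaction with the stabilised ylide should give the E-enal and is neutral enough to leave the α-oxygenated C7 centre intact.

Step 14
Reactants: 27 (E)-enal
Product: 28 (Z)-α-iodoenal (iodine on C5)
Conditions: I2 (2 equiv), pyridine, DMAP (0.2 equiv), CH2Cl2, 0 °C → rt
Reagents that add atoms: iodine, II
Why: Amine-catalysed α-iodination of the enal (conjugate addition, iodination, elimination) should give the thermodynamic Z-iodoenal with iodine cis to C7, so that the later C4 substituent is cis to C7 as the target requires.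

Step 15
Reactants: 28 (Z)-α-iodoenal
Product: 29 (Z)-2-iodoallylic alcohol (C16–OH; C17 epimers)
Conditions: NaBH4, CeCl3·7H2O, MeOH, −78 °C
Reagents that add atoms: none
Why: Luche 1,2-reduction should reduce the aldehyde only, leaving the lactone and the alkenyl iodide.

Step 16
Reactants: 29 iodoallylic alcohol (C17 epimers)
Product: 30 (17R)-iodoallylic alcohol
Conditions: DBU (0.5 equiv), toluene, 60–80 °C
Reagents that add atoms: none
Why: Base-mediated epimerisation of the α-methyl lactone should converge on the thermodynamic isomer, in which the C17 methyl is trans to the bulky C9-bearing branch on the adjacent quaternary C8 (cis to the hydroxyl), as in the target.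

Step 17
Reactants: 30 (17R)-iodoallylic alcohol
Product: 31 2-(hydroxymethyl)-1,3-dienyl lactone (C4 vinyl installed)
Conditions: Bu3SnCH=CH2 (1.5 equiv), Pd(PPh3)4 (5 mol%), CuI (10 mol%), DMF, 40 °C
Reagents that add atoms: tributyl(vinyl)stannane, C=C[Sn](CCCC)(CCCC)CCCC
Why: Stille coupling of the alkenyl iodide proceeds with retention, so the new vinyl group (C4) is cis to C7 and the free C16 hydroxyl avoids loss of an allylic leaving group.

Step 18
Reactants: 31 tris-silyl dienyl lactone
Product: 32 pentaol (C2, C8, C9, C14, C16 hydroxyls)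
Conditions: HF·pyridine, pyridine/THF, 0 °C → rt
Reagents that add atoms: none
Why: Buffered fluoride desilylation should remove the three silyl ethers without ionising the allylic positions or opening the lactone.

Step 19
Reactants: 32 pentaol
Product: 33 2,9,14,16-tetraacetate (seco-triene)
Conditions: Ac2O, pyridine, DMAP (cat.), CH2Cl2, 0 °C → rt
Reagents that add atoms: acetic anhydride, CC(=O)OC(C)=O
Why: Acylation should esterify the primary and the three secondary hydroxyls while the hindered tertiary C8 hydroxyl of the β-hydroxy lactone stays free.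

Step 20
Reactants: 33 tetraacetate seco-triene
Product: 34 CNP0269068.1 (target)
Conditions: second-generation Grubbs catalyst (10 mol%), 1,4-benzoquinone (20 mol%), toluene (0.5 mM), 80 °C
Reagents that add atoms: none
Why: Ring-closing metathesis between the C2 vinyl group and the terminal vinyl of the diene closes ring B with loss of ethene; the two trans ring fusions pre-organise the chain, ring strain should enforce the 3Z geometry, and the 1,1-disubstituted and trisubstituted alkenes should not compete.

**Compound list** (TBS written out in SMILES)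
1 | (±)-pent-1-en-4-yn-3-ol | C=CC(O)C#C | starting material
2 | (S)-pent-1-en-4-yn-3-ol | C=C[C@H](O)C#C | intermediate
3 | cyclic alkenylmagnesium alkoxide chelate (Mg on terminal alkene carbon, cis to the carbinol) | C=C[C@@H]1O[Mg]C=C1C | intermediate
4 | (3S,1Z)-1-iodo-2-methylpenta-1,4-dien-3-ol | I/C=C(C)\[C@@H](O)C=C | intermediate
5 | 2-bromoprop-2-en-1-ol | C=C(Br)CO | starting material
6 | chloro[3-(lithiooxy)prop-1-en-2-yl]zinc | [Li]OCC(=C)[Zn]Cl | intermediate
7 | (3Z,5S)-4-methyl-2-methylidenehepta-3,6-diene-1,5-diol | C=C(CO)/C=C(C)\[C@@H](O)C=C | intermediate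
8 | 2-[(tert-butyldimethylsilyl)oxy]acetic acid | O=C(O)CO[Si](C)(C)C(C)(C)C | starting material
9 | (3Z,5S)-5-hydroxy-4-methyl-2-methylidenehepta-3,6-dien-1-yl 2-[(tert-butyldimethylsilyl)oxy]acetate | C=C(COC(=O)CO[Si](C)(C)C(C)(C)C)/C=C(C)\[C@@H](O)C=C | intermediate
10 | dibutyl vinylboronate | C=CB(OCCCC)OCCCC | starting material
11 | mixed butyl vinylboronate of 9 (boron on the C2 oxygen) | C=C(COC(=O)CO[Si](C)(C)C(C)(C)C)/C=C(C)\[C@@H](OB(OCCCC)C=C)C=C | intermediate
12 | cis-fused 2-butoxy-1,2-oxaborolane cycloadduct (B on C14, O on C2, C10=C11 alkene) | O=C(CO[Si](C)(C)C(C)(C)C)OCC1=C[C@@]2(C)[C@H](C=C)OB(OCCCC)[C@H]2CC1 | intermediate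
13 | [(3R,4S)-4-hydroxy-3-[(1S)-1-hydroxyprop-2-en-1-yl]-3-methylcyclohex-1-en-1-yl]methyl 2-[(tert-butyldimethylsilyl)oxy]acetate (C2–OH and C14–OH α, C15 methyl β) | O=C(CO[Si](C)(C)C(C)(C)C)OCC1=C[C@@](C)([C@@H](O)C=C)[C@@H](O)CC1 | intermediate
14 | 2,14-bis-O-TBS ether of 13 | O=C(CO[Si](C)(C)C(C)(C)C)OCC1=C[C@@](C)([C@@H](O[Si](C)(C)C(C)(C)C)C=C)[C@@H](O[Si](C)(C)C(C)(C)C)CC1 | intermediate
15 | (Z)-trimethylsilyl ketene acetal of 14 (OSiMe3 cis to OTBS) | C[Si](C)(C)O/C(OCC1=C[C@@](C)([C@@H](O[Si](C)(C)C(C)(C)C)C=C)[C@@H](O[Si](C)(C)C(C)(C)C)CC1)=C\O[Si](C)(C)C(C)(C)C | intermediate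
16 | trimethylsilyl ester of 17 | C=C1CC[C@H](O[Si](C)(C)C(C)(C)C)[C@](C)([C@@H](O[Si](C)(C)C(C)(C)C)C=C)[C@H]1[C@H](O[Si](C)(C)C(C)(C)C)C(=O)O[Si](C)(C)C | intermediate
17 | (1R,2S,9S,10S,14S)-2,9,14-tris-O-TBS acid: ring A with C11 exocyclic methylene, C10 (H α) bearing CH(OTBS)CO2H | C=C1CC[C@H](O[Si](C)(C)C(C)(C)C)[C@](C)([C@@H](O[Si](C)(C)C(C)(C)C)C=C)[C@H]1[C@H](O[Si](C)(C)C(C)(C)C)C(=O)O | intermediate
18 | acyl imidazole of 17 | C=C1CC[C@H](O[Si](C)(C)C(C)(C)C)[C@](C)([C@@H](O[Si](C)(C)C(C)(C)C)C=C)[C@H]1[C@H](O[Si](C)(C)C(C)(C)C)C(=O)n2ccnc2 | intermediate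
19 | N-methoxy-N-methylamide of 17 | C=C1CC[C@H](O[Si](C)(C)C(C)(C)C)[C@](C)([C@@H](O[Si](C)(C)C(C)(C)C)C=C)[C@H]1[C@H](O[Si](C)(C)C(C)(C)C)C(=O)N(C)OC | intermediate
20 | vinyl ketone (C8=O, C7=C6 vinyl) | C=C1CC[C@H](O[Si](C)(C)C(C)(C)C)[C@](C)([C@@H](O[Si](C)(C)C(C)(C)C)C=C)[C@H]1[C@H](O[Si](C)(C)C(C)(C)C)C(=O)C=C | intermediate
21 | propanoic acid | CCC(=O)O | starting material
22 | dilithium prop-1-ene-1,1-bis(olate) | CC=C(O[Li])O[Li] | intermediate
23 | β-hydroxy acid: C8 (configured as in target) bearing OH, vinyl and CH(CH3)CO2H; C17 epimers | C=C1CC[C@H](O[Si](C)(C)C(C)(C)C)[C@](C)([C@@H](O[Si](C)(C)C(C)(C)C)C=C)[C@H]1[C@H](O[Si](C)(C)C(C)(C)C)[C@@](O)(C=C)C(C)C(=O)O | intermediate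
24 | iodomethyl γ-lactone (C7 and C8 as in target; C17 epimers) | C=C1CC[C@H](O[Si](C)(C)C(C)(C)C)[C@](C)([C@@H](O[Si](C)(C)C(C)(C)C)C=C)[C@H]1[C@H](O[Si](C)(C)C(C)(C)C)[C@@]2(O)[C@H](CI)OC(=O)C2C | intermediate
25 | alkoxydimethylsulfonium tetrafluoroborate of the C6 carbinol | C=C1CC[C@H](O[Si](C)(C)C(C)(C)C)[C@](C)([C@@H](O[Si](C)(C)C(C)(C)C)C=C)[C@H]1[C@H](O[Si](C)(C)C(C)(C)C)[C@@]2(O)[C@H](CO[S+](C)C)OC(=O)C2C.F[B-](F)(F)F | intermediate
26 | C6 aldehyde lactone (C17 epimers) | C=C1CC[C@H](O[Si](C)(C)C(C)(C)C)[C@](C)([C@@H](O[Si](C)(C)C(C)(C)C)C=C)[C@H]1[C@H](O[Si](C)(C)C(C)(C)C)[C@@]2(O)[C@H](C=O)OC(=O)C2C | intermediate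
27 | (E)-enal lactone (C17 epimers) | C=C1CC[C@H](O[Si](C)(C)C(C)(C)C)[C@](C)([C@@H](O[Si](C)(C)C(C)(C)C)C=C)[C@H]1[C@H](O[Si](C)(C)C(C)(C)C)[C@@]2(O)[C@H](/C=C/C=O)OC(=O)C2C | intermediate
28 | (Z)-α-iodoenal lactone (C17 epimers) | C=C1CC[C@H](O[Si](C)(C)C(C)(C)C)[C@](C)([C@@H](O[Si](C)(C)C(C)(C)C)C=C)[C@H]1[C@H](O[Si](C)(C)C(C)(C)C)[C@@]2(O)[C@H](/C=C(\I)C=O)OC(=O)C2C | intermediate
29 | (Z)-2-iodoallylic alcohol lactone (C17 epimers) | C=C1CC[C@H](O[Si](C)(C)C(C)(C)C)[C@](C)([C@@H](O[Si](C)(C)C(C)(C)C)C=C)[C@H]1[C@H](O[Si](C)(C)C(C)(C)C)[C@@]2(O)[C@H](/C=C(\I)CO)OC(=O)C2C | intermediate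
30 | (17R)-(Z)-2-iodoallylic alcohol lactone (all centres as in target) | C=C1CC[C@H](O[Si](C)(C)C(C)(C)C)[C@](C)([C@@H](O[Si](C)(C)C(C)(C)C)C=C)[C@H]1[C@H](O[Si](C)(C)C(C)(C)C)[C@@]2(O)[C@H](/C=C(\I)CO)OC(=O)[C@@H]2C | intermediate
31 | tris-O-TBS 2-(hydroxymethyl)buta-1,3-dienyl lactone (vinyl cis to C7) | C=C1CC[C@H](O[Si](C)(C)C(C)(C)C)[C@](C)([C@@H](O[Si](C)(C)C(C)(C)C)C=C)[C@H]1[C@H](O[Si](C)(C)C(C)(C)C)[C@@]2(O)[C@H](/C=C(\C=C)CO)OC(=O)[C@@H]2C | intermediate
32 | seco-triene pentaol | C=C1CC[C@H](O)[C@](C)([C@@H](O)C=C)[C@H]1[C@H](O)[C@@]2(O)[C@H](/C=C(\C=C)CO)OC(=O)[C@@H]2C | intermediate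
33 | seco-triene 2,9,14,16-tetraacetate | C=C1CC[C@H](OC(C)=O)[C@](C)([C@@H](OC(C)=O)C=C)[C@H]1[C@H](OC(C)=O)[C@@]2(O)[C@H](/C=C(\C=C)COC(C)=O)OC(=O)[C@@H]2C | intermediate
34 | CNP0269068.1, (1R,2S,3Z,5E,7S,8S,9S,10S,14S,17R)-2,9,14,16-tetraacetoxy-8-hydroxybriara-3,5,11(20)-trien-19,7-olide | C=C1CC[C@H](OC(C)=O)[C@]2(C)[C@@H](OC(C)=O)/C=C\C(COC(C)=O)=C/[C@@H]3OC(=O)[C@H](C)[C@@]3(O)[C@@H](OC(C)=O)[C@@H]12 | target

**Totals:** 20 steps; longest linear sequence 20 steps (1 → 34).

**Steps most likely to fail**

Step 5. The mixed boronate may form incompletely at the hindered carbinol, and the slow cycloaddition at the fully substituted diene terminus may be outrun by a 1,5-hydrogen shift or diene oligomerisation. The fallback replaces the reversible boron tether by a covalent silicon tether. It sets out from 9: silylation of the C2 hydroxyl with chloro(dimethyl)vinylsilane and imidazole would give the vinylsilyl ether F1, a purifiable triene. Heating it (toluene, 170–180 °C, sealed tube) should give the cis-fused oxasilolane cycloadduct F2 by the same face-selective closure. Tamao–Fleming oxidation (H2O2, KF, KHCO3, THF) would turn the C–Si bond into the C14 hydroxyl with retention and return to the route at 13.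

Step 10. Facial selectivity at the C8 ketone may be poor or reversed, and conjugate addition to the vinyl ketone may compete. If the ketone prefers attack anti to the ring A branch, the fallback attaches the two carbon groups in the reverse order so that the same preference gives the required centre. It sets out from 19: EtMgBr would give the ethyl ketone F3. Its titanium enolate (TiCl4, iPr2NEt, CH2Cl2, −78 °C) with trimethyl orthoformate would give the β-keto dimethyl acetal F4. Addition of vinylmagnesium bromide promoted by CeCl3 would give the tertiary carbinol acetal F5. Mild acetal hydrolysis (aqueous oxalic acid, THF) would give the β-hydroxy aldehyde F6, and Pinnick oxidation (NaClO2, NaH2PO4, 2-methylbut-2-ene) returns to the route at 23.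

Step 20. Ring closure may stall through an unreactive ruthenium dienylidene or acetate chelation, or divert to oligomers. The fallback forms the C4–C5 bond instead of the C3=C4 bond. It sets out from 30: an intramolecular Heck reaction of the alkenyl iodide onto the C2 vinyl group (Pd(OAc)2, PPh3, Ag2CO3, MeCN, high dilution, 70 °C), with β-hydride elimination into conjugation, should give the ring B tris-silyl macrocycle F7. Desilylation with HF·pyridine would give the macrocyclic pentaol F8, and acetylation as in step 19 returns to the route at 34.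

**Further compounds**
F1 | step 5 | dimethyl(vinyl)silyl ether of 9 at the C2 oxygen | C=C(COC(=O)CO[Si](C)(C)C(C)(C)C)/C=C(C)\[C@@H](O[Si](C)(C)C=C)C=C
F2 | step 5 | cis-fused 2,2-dimethyl-1,2-oxasilolane cycloadduct (Si on C14, O on C2) | O=C(CO[Si](C)(C)C(C)(C)C)OCC1=C[C@@]2(C)[C@H](C=C)O[Si](C)(C)[C@H]2CC1
F3 | step 10 | ethyl ketone (C8=O with C17H2–C18H3) | C=C1CC[C@H](O[Si](C)(C)C(C)(C)C)[C@](C)([C@@H](O[Si](C)(C)C(C)(C)C)C=C)[C@H]1[C@H](O[Si](C)(C)C(C)(C)C)C(=O)CC
F4 | step 10 | β-keto dimethyl acetal (C19 as CH(OMe)2; C17 epimers) | C=C1CC[C@H](O[Si](C)(C)C(C)(C)C)[C@](C)([C@@H](O[Si](C)(C)C(C)(C)C)C=C)[C@H]1[C@H](O[Si](C)(C)C(C)(C)C)C(=O)C(C)C(OC)OC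
F5 | step 10 | tertiary vinyl carbinol dimethyl acetal (C17 epimers) | C=C1CC[C@H](O[Si](C)(C)C(C)(C)C)[C@](C)([C@@H](O[Si](C)(C)C(C)(C)C)C=C)[C@H]1[C@H](O[Si](C)(C)C(C)(C)C)[C@@](O)(C=C)C(C)C(OC)OC
F6 | step 10 | β-hydroxy aldehyde (C19 aldehyde; C17 epimers) | C=C1CC[C@H](O[Si](C)(C)C(C)(C)C)[C@](C)([C@@H](O[Si](C)(C)C(C)(C)C)C=C)[C@H]1[C@H](O[Si](C)(C)C(C)(C)C)[C@@](O)(C=C)C(C)C=O
F7 | step 20 | 2,9,14-tris-O-TBS macrocycle with free C16 and C8 hydroxyls | C=C1CC[C@H](O[Si](C)(C)C(C)(C)C)[C@]2(C)[C@@H](O[Si](C)(C)C(C)(C)C)/C=C\C(CO)=C/[C@@H]3OC(=O)[C@H](C)[C@@]3(O)[C@@H](O[Si](C)(C)C(C)(C)C)[C@@H]12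
F8 | step 20 | macrocyclic pentaol (tetra-deacetyl target) | C=C1CC[C@H](O)[C@]2(C)[C@@H](O)/C=C\C(CO)=C/[C@@H]3OC(=O)[C@H](C)[C@@]3(O)[C@@H](O)[C@@H]12
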